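The six-membered ring is disconnected at the C1–C2 bond (C1 chain-bearing carbinol, C3 secondary carbinol, C4=C5 olefin, C6 methylene). The hydroxyl at C1 and the oxygen at C3 flank C2 in an aldol relationship, and the ring olefin C4=C5 is cis by necessity, so the ring maps onto an open-chain cis keto enone whose β-keto ester carbon becomes C2. One catalytic enantioselective intramolecular aldol addition closes the ring, forms C1–C2 and sets the tertiary carbinol. Its precursor, allyl (4Z,19Z)-3,7-dioxo-23-phenyltricosa-4,19-dienoate, is released from a stable cis-ene-diol by double oxidation directly before use; deallylative decarboxylation and a catalyst-controlled carbonyl reduction then give the cis diol.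

Key step: step 10

Assumption: one pseudoenantiomer of the amine–thiourea is taken to give the (S)-configured tertiary carbinol, though which one is not assigned in advance; compounds 11, 13, 16 and 17 are carried as stereoisomer mixtures because their carbinol centres are oxidised in step 9.

Step 1
Reactants: 1 12-bromododecan-1-ol
Product: 2 12-bromododecanal
Conditions: (2,2,6,6-tetramethylpiperidin-1-yl)oxyl (TEMPO, 0.1 equiv), PhI(OAc)2 (1.1 equiv), CH2Cl2, rt
Reagents that add atoms: none
Why: Oxoammonium-mediated (TEMPO/PhI(OAc)2) oxidation of a primary alcohol should stop at the aldehyde and leaves the primary bromide untouched.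

Step 2
Reactants: 3 (4-bromobutyl)benzene
Product: 4 triphenyl(4-phenylbutyl)phosphonium bromide
Conditions: PPh3, toluene, reflux
Reagents that add atoms: triphenylphosphine, c1ccc(cc1)P(c1ccccc1)c1ccccc1
Why: SN2 quaternisation of triphenylphosphine by a primary alkyl bromide gives the phosphonium salt needed for the Wittig reaction.

Step 3
Reactants: 4 triphenyl(4-phenylbutyl)phosphonium bromide; 2 12-bromododecanal
Product: 6 [(4Z)-16-bromohexadec-4-en-1-yl]benzene, via phosphorus ylide 5 (not isolated)
Conditions: NaN(SiMe3)2, THF, −78 °C; then 2, −78 °C to rt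
Reagents that add atoms: none
Why: Wittig olefination of a non-stabilised ylide under lithium-free conditions should give the cis olefin through the kinetically preferred cis-oxaphosphetane, the aldehyde reacting far faster with the ylide than the remote primary bromide.

Step 4
Reactants: 6 [(4Z)-16-bromohexadec-4-en-1-yl]benzene
Product: 8 (13Z)-17-phenylheptadec-13-enal, via Grignard reagent 7 (not isolated)
Conditions: Mg turnings, THF, 40 °C; then DMF, 0 °C; then H2O
Reagents that add atoms: N,N-dimethylformamide, CN(C)C=O
Why: Bouveault aldehyde synthesis, in which the primary Grignard reagent adds once to DMF and the magnesium hemiaminal releases the one-carbon-homologated aldehyde only on aqueous work-up.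

Step 5
Reactants: 8 (13Z)-17-phenylheptadec-13-enal; 9 propargyl bromide
Product: 11 (16Z)-20-phenylicos-16-en-1-yn-4-ol (racemic), via allenylzinc bromide 10 (not isolated)
Conditions: Zn dust, THF, 0 °C to rt; then H2O
Reagents that add atoms: none
Why: Barbier propargylation, in which the allenylzinc species formed in the flask adds to the aldehyde in the SE2' sense to give the homopropargylic alcohol, whose configuration is immaterial because this carbon becomes a ketone in step 9.

Step 6
Reactants: 11 (16Z)-20-phenylicos-16-en-1-yn-4-ol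
Product: 13 (17Z)-5-hydroxy-21-phenylhenicos-17-en-2-ynal, via dilithio derivative 12 (not isolated)
Conditions: n-BuLi (2.1 equiv), THF, −78 to −20 °C; DMF, −78 to 0 °C; inverse quench into cold pH 7 phosphate buffer
Reagents that add atoms: N,N-dimethylformamide, CN(C)C=O
Why: Formylation of a lithium acetylide with DMF, in which the second equivalent of base masks the hydroxyl as an alkoxide that is inert to DMF and the buffered inverse quench releases the ynal without conjugate addition of dimethylamine.

Step 7
Reactants: 13 (17Z)-5-hydroxy-21-phenylhenicos-17-en-2-ynal; 14 allyl acetate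
Product: 16 prop-2-enyl (19Z)-3,7-dihydroxy-23-phenyltricos-19-en-4-ynoate (mixture of diastereomers), via lithium enolate 15 (not isolated)
Conditions: LiN(i-Pr)2 (3.2 equiv), 14 (3.3 equiv), THF, −78 °C; then 13, −78 °C; then H2O
Reagents that add atoms: none
Why: Aldol addition of a lithium ester enolate to the ynal carbonyl (1,2-addition at −78 °C), with excess enolate compensating for the free hydroxyl, and with no need for diastereocontrol because both carbinol centres are oxidised later.

Step 8
Reactants: 16 prop-2-enyl (19Z)-3,7-dihydroxy-23-phenyltricos-19-en-4-ynoate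
Product: 17 prop-2-enyl (4Z,19Z)-3,7-dihydroxy-23-phenyltricosa-4,19-dienoate (mixture of diastereomers)
Conditions: H2 (1 atm), Lindlar catalyst (Pd on CaCO3 poisoned with Pb(OAc)2), quinoline, EtOAc, rt, stopped after 1 equiv H2
Reagents that add atoms: none
Why: Lindlar semi-hydrogenation delivers both hydrogens to one face of the triple bond and so should give the cis olefin, the alkyne being bound much more strongly to the poisoned surface than the allyl ester olefin or the chain olefin.

Step 9
Reactants: 17 prop-2-enyl (4Z,19Z)-3,7-dihydroxy-23-phenyltricosa-4,19-dienoate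
Product: 18 prop-2-enyl (4Z,19Z)-3,7-dioxo-23-phenyltricosa-4,19-dienoate
Conditions: Dess–Martin periodinane (3 equiv), pyridine, CH2Cl2, 0 °C; pentane, filtration through Celite and Florisil; used at once
Reagents that add atoms: none
Why: Dess–Martin oxidation turns the allylic and the homoallylic carbinol into the enone and the β,γ-unsaturated ketone under buffered, non-enolising conditions that keep the cis geometry and the olefin position, and unveiling both carbonyl groups only here keeps the labile cis keto enone out of every earlier step.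

Step 10
Reactants: 18 prop-2-enyl (4Z,19Z)-3,7-dioxo-23-phenyltricosa-4,19-dienoate
Product: 19 prop-2-enyl (1R,6S)-6-hydroxy-2-oxo-6-[(12Z)-16-phenylhexadec-12-en-1-yl]cyclohex-3-ene-1-carboxylate
Conditions: N-[3,5-bis(trifluoromethyl)phenyl]thiourea of 9-amino-9-deoxy-epi-quinidine or 9-amino-9-deoxy-epi-quinine (10 mol %, the pseudoenantiomer that furnishes (6S)-19), toluene (0.02 M), −40 °C; cold filtration through neutral silica
Reagents that add atoms: none
Why: Proposed new method: the quinuclidine nitrogen of the catalyst deprotonates the β-keto ester at C2 of 18 while the thiourea hydrogen-bonds the C7 ketone, and the bound enolate carbon C2 adds to C7 to create the ring bond C1–C2 of the target numbering, the closest known reaction type being the amine–thiourea-catalysed enantioselective intramolecular aldol addition of 1,3-dicarbonyl compounds to ketones, with the base-induced ring-opening and aldol cyclisation of pyrylium salts to phenols as the precedent for the connectivity. The single ring closes in the 6-(enolendo)-exo-trig mode, which is feasible because the cis geometry of the C4=C5 olefin brings the nucleophilic carbon C2 and the carbonyl carbon C7 into proximity. Of the two new stereocentres only the tertiary carbinol matters: it is set by the catalyst, which selects the enantioface of the C7 carbonyl inside the hydrogen-bonded ion pair, whereas the ester-bearing centre is epimerisable and is removed in step 11. The step needs C-attack from C2 in preference to deprotonation at C6, to O-cyclisation to a pyranol and to loss of water to the 6-alkylsalicylate; the much higher acidity of the β-keto ester C2–H lets a weak tertiary amine serve as the only base, hemiketal formation is reversible whereas C–C bond formation should not be at −40 °C, and the absence of acid, the low temperature and the neutral filtration should keep the tertiary hydroxyl in place.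

Step 11
Reactants: 19 prop-2-enyl (1R,6S)-6-hydroxy-2-oxo-6-[(12Z)-16-phenylhexadec-12-en-1-yl]cyclohex-3-ene-1-carboxylate
Product: 21 (5S)-5-hydroxy-5-[(12Z)-16-phenylhexadec-12-en-1-yl]cyclohex-2-en-1-one, via β-keto acid 20 (not isolated)
Conditions: Pd(PPh3)4 (5 mol %), morpholine (1.2 equiv), THF, 0 °C to rt
Reagents that add atoms: none
Why: Tsuji deallylation–decarboxylation, in which zerovalent palladium ionises the allyl ester, morpholine captures the allyl group and the β-keto acid loses CO2 at room temperature under near-neutral conditions that should leave the tertiary β-hydroxyl and its configuration untouched.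

Step 12
Reactants: 21 (5S)-5-hydroxy-5-[(12Z)-16-phenylhexadec-12-en-1-yl]cyclohex-2-en-1-one
Product: 23 (1S,3S)-1-[(12Z)-16-phenylhexadec-12-en-1-yl]cyclohex-4-ene-1,3-diol, via bis(catecholborate) 22 (not isolated)
Conditions: (R)-2-methyl-CBS-oxazaborolidine [(3aR)-1-methyl-3,3-diphenyltetrahydro-1H,3H-pyrrolo[1,2-c][1,3,2]oxazaborole] (0.2 equiv), catecholborane (3 equiv), toluene, −78 °C; then H2O
Reagents that add atoms: none
Why: Corey–Bakshi–Shibata reduction, in which the (R)-oxazaborolidine–catecholborane complex binds the enone carbonyl with the alkenyl arm as the large group and should deliver hydride to the face that gives the (S)-allylic carbinol, which is also the face opposite to the borylated tertiary oxygen, so that catalyst and substrate bias both lead to the cis diol, while catecholborane at −78 °C neither hydroborates the olefins nor reduces the s-trans enone in the 1,4 sense.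

Compound list
1 | 12-bromododecan-1-ol | OCCCCCCCCCCCCBr | starting material
2 | 12-bromododecanal | O=CCCCCCCCCCCCBr | intermediate
3 | (4-bromobutyl)benzene | BrCCCCc1ccccc1 | starting material
4 | triphenyl(4-phenylbutyl)phosphonium bromide | [Br-].c1ccccc1CCCC[P+](c1ccccc1)(c1ccccc1)c1ccccc1 | intermediate
5 | triphenyl(4-phenylbutylidene)phosphorane (ylide, formed in the flask) | c1ccccc1CCCC=P(c1ccccc1)(c1ccccc1)c1ccccc1 | intermediate
6 | [(4Z)-16-bromohexadec-4-en-1-yl]benzene | BrCCCCCCCCCCC/C=C\CCCc1ccccc1 | intermediate
7 | [(12Z)-16-phenylhexadec-12-en-1-yl]magnesium bromide (formed in the flask) | Br[Mg]CCCCCCCCCCC/C=C\CCCc1ccccc1 | intermediate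
8 | (13Z)-17-phenylheptadec-13-enal | O=CCCCCCCCCCCC/C=C\CCCc1ccccc1 | intermediate
9 | propargyl bromide (3-bromoprop-1-yne) | C#CCBr | starting material
10 | propa-1,2-dien-1-ylzinc bromide (formed in the flask) | C=C=C[Zn]Br | intermediate
11 | (16Z)-20-phenylicos-16-en-1-yn-4-ol (racemic) | C#CCC(O)CCCCCCCCCCC/C=C\CCCc1ccccc1 | intermediate
12 | lithium (16Z)-1-lithio-20-phenylicos-16-en-1-yn-4-olate (formed in the flask) | [Li]C#CCC(O[Li])CCCCCCCCCCC/C=C\CCCc1ccccc1 | intermediate
13 | (17Z)-5-hydroxy-21-phenylhenicos-17-en-2-ynal (racemic) | O=CC#CCC(O)CCCCCCCCCCC/C=C\CCCc1ccccc1 | intermediate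
14 | allyl acetate (prop-2-enyl acetate) | CC(=O)OCC=C | starting material
15 | lithium 1-(prop-2-enyloxy)ethen-1-olate (formed in the flask) | C=C(O[Li])OCC=C | intermediate
16 | prop-2-enyl (19Z)-3,7-dihydroxy-23-phenyltricos-19-en-4-ynoate (mixture of diastereomers) | C=CCOC(=O)CC(O)C#CCC(O)CCCCCCCCCCC/C=C\CCCc1ccccc1 | intermediate
17 | prop-2-enyl (4Z,19Z)-3,7-dihydroxy-23-phenyltricosa-4,19-dienoate (mixture of diastereomers) | C=CCOC(=O)CC(O)/C=C\CC(O)CCCCCCCCCCC/C=C\CCCc1ccccc1 | intermediate
18 | prop-2-enyl (4Z,19Z)-3,7-dioxo-23-phenyltricosa-4,19-dienoate | C=CCOC(=O)CC(=O)/C=C\CC(=O)CCCCCCCCCCC/C=C\CCCc1ccccc1 | intermediate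
19 | prop-2-enyl (1R,6S)-6-hydroxy-2-oxo-6-[(12Z)-16-phenylhexadec-12-en-1-yl]cyclohex-3-ene-1-carboxylate (ester-bearing C1 epimerisable, drawn trans to the hydroxyl) | O=C1C=CC[C@@](O)(CCCCCCCCCCC/C=C\CCCc2ccccc2)[C@H]1C(=O)OCC=C | intermediate
20 | (1R,6S)-6-hydroxy-2-oxo-6-[(12Z)-16-phenylhexadec-12-en-1-yl]cyclohex-3-ene-1-carboxylic acid (formed in the flask) | O=C1C=CC[C@@](O)(CCCCCCCCCCC/C=C\CCCc2ccccc2)[C@H]1C(=O)O | intermediate
21 | (5S)-5-hydroxy-5-[(12Z)-16-phenylhexadec-12-en-1-yl]cyclohex-2-en-1-one | O=C1C=CC[C@@](O)(CCCCCCCCCCC/C=C\CCCc2ccccc2)C1 | intermediate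
22 | 2,2'-{[(1S,3S)-1-[(12Z)-16-phenylhexadec-12-en-1-yl]cyclohex-4-ene-1,3-diyl]bis(oxy)}bis(1,3,2-benzodioxaborole) (formed in the flask) | c1ccc2OB(Oc2c1)O[C@@H]1C=CC[C@@](OB2Oc3ccccc3O2)(CCCCCCCCCCC/C=C\CCCc2ccccc2)C1 | intermediate
23 | (1S,3S)-1-[(12Z)-16-phenylhexadec-12-en-1-yl]cyclohex-4-ene-1,3-diol | O[C@@H]1C=CC[C@@](O)(CCCCCCCCCCC/C=C\CCCc2ccccc2)C1 | target

Total step count: 12. Longest linear sequence: 11 steps (steps 1 and 3 to 12, from 12-bromododecan-1-ol); step 2 is the only branch.

Steps most likely to fail

Step 10, the one step beyond known chemistry. The enolate may close through oxygen instead of carbon, the cis enone may isomerise before it cyclises, the aldol adduct may lose water and aromatise, or the enantioface selection may be poor. The fallback uses known reaction types only, sets out from bromide 6 and returns to the route at enone 21.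
- Grignard reagent 7, made as in step 4, is added to 3-ethoxycyclohex-2-en-1-one (THF, 0 °C) to give 3-ethoxy-1-[(12Z)-16-phenylhexadec-12-en-1-yl]cyclohex-2-en-1-ol F1. On work-up with dilute HCl this loses ethanol (Stork–Danheiser transposition) to give 3-[(12Z)-16-phenylhexadec-12-en-1-yl]cyclohex-2-en-1-one F2.
- Iminium-catalysed nucleophilic epoxidation with aqueous H2O2 and a 9-amino-9-deoxy-epi-cinchona primary amine trifluoroacetate should give (1S,6S)-6-[(12Z)-16-phenylhexadec-12-en-1-yl]-7-oxabicyclo[4.1.0]heptan-2-one F3. The pseudoenantiomer of the amine is chosen for the required sense, and the isolated cis olefin is inert to the nucleophilic oxidant.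
- Reductive cleavage of the α-carbon–oxygen bond with SmI2 (THF/MeOH, −90 °C) gives (3S)-3-hydroxy-3-[(12Z)-16-phenylhexadec-12-en-1-yl]cyclohexan-1-one F4, in which the tertiary carbinol is already in place.
- LiN(i-Pr)2 (2.2 equiv) and Me3SiCl silylate the hydroxyl and form the less substituted enol silane, trimethyl({(5S)-5-[(12Z)-16-phenylhexadec-12-en-1-yl]-5-[(trimethylsilyl)oxy]cyclohex-1-en-1-yl}oxy)silane F5.
- Saegusa–Ito dehydrogenation with Pd(OAc)2 in MeCN gives (5S)-5-[(12Z)-16-phenylhexadec-12-en-1-yl]-5-[(trimethylsilyl)oxy]cyclohex-2-en-1-one F6, and AcOH/THF/H2O removes the silyl ether to give 21.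

Step 9. After the first oxidation the cis hydroxy ketone may close to a six-membered hemiketal and lose water, the second oxidation may stall, or the cis enone may isomerise during isolation. The fallback sets out from alkyne diol 16 and returns at 18. Both carbinols are oxidised while the triple bond still holds the two oxygen functions apart (Dess–Martin periodinane, pyridine, CH2Cl2, 0 °C), giving prop-2-enyl (19Z)-3,7-dioxo-23-phenyltricos-19-en-4-ynoate F7. The cis olefin is then introduced last by semi-hydrogenation of the activated triple bond over Lindlar catalyst without quinoline at 0 °C, which gives 18 for immediate use in step 10.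

Step 8. Hydrogen uptake may run on into the allyl ester olefin or the new cis olefin, or the cis olefin may isomerise on the catalyst. The fallback sets out from alcohol 11 and returns at diol 17; the cis olefin is made before the allyl ester is present and is then locked in a ring.
- Dilithio derivative 12, made as in step 6, is trapped with paraformaldehyde to give (17Z)-21-phenylhenicos-17-en-2-yne-1,5-diol F8.
- Lindlar semi-hydrogenation, now with no terminal olefin in the molecule, gives (2Z,17Z)-21-phenylhenicosa-2,17-diene-1,5-diol F9.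
- Oxidative lactonisation with TEMPO/PhI(OAc)2 gives 6-[(12Z)-16-phenylhexadec-12-en-1-yl]-5,6-dihydro-2H-pyran-2-one F10.
- i-Bu2AlH at −78 °C gives 6-[(12Z)-16-phenylhexadec-12-en-1-yl]-5,6-dihydro-2H-pyran-2-ol F11. Its lithium lactolate opens to the cis hydroxy enal, which undergoes aldol addition with an excess of lithium enolate 15 (THF, −78 to −40 °C) to give 17.

Further compounds
F1 | step 10 | 3-ethoxy-1-[(12Z)-16-phenylhexadec-12-en-1-yl]cyclohex-2-en-1-ol | CCOC1=CC(O)(CCCCCCCCCCC/C=C\CCCc2ccccc2)CCC1
F2 | step 10 | 3-[(12Z)-16-phenylhexadec-12-en-1-yl]cyclohex-2-en-1-one | O=C1C=C(CCCCCCCCCCC/C=C\CCCc2ccccc2)CCC1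
F3 | step 10 | (1S,6S)-6-[(12Z)-16-phenylhexadec-12-en-1-yl]-7-oxabicyclo[4.1.0]heptan-2-one | O=C1CCC[C@]2(CCCCCCCCCCC/C=C\CCCc3ccccc3)O[C@H]12
F4 | step 10 | (3S)-3-hydroxy-3-[(12Z)-16-phenylhexadec-12-en-1-yl]cyclohexan-1-one | O=C1CCC[C@@](O)(CCCCCCCCCCC/C=C\CCCc2ccccc2)C1
F5 | step 10 | trimethyl({(5S)-5-[(12Z)-16-phenylhexadec-12-en-1-yl]-5-[(trimethylsilyl)oxy]cyclohex-1-en-1-yl}oxy)silane | C[Si](C)(C)OC1=CCC[C@@](O[Si](C)(C)C)(CCCCCCCCCCC/C=C\CCCc2ccccc2)C1
F6 | step 10 | (5S)-5-[(12Z)-16-phenylhexadec-12-en-1-yl]-5-[(trimethylsilyl)oxy]cyclohex-2-en-1-one | O=C1C=CC[C@@](O[Si](C)(C)C)(CCCCCCCCCCC/C=C\CCCc2ccccc2)C1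
F7 | step 9 | prop-2-enyl (19Z)-3,7-dioxo-23-phenyltricos-19-en-4-ynoate | C=CCOC(=O)CC(=O)C#CCC(=O)CCCCCCCCCCC/C=C\CCCc1ccccc1
F8 | step 8 | (17Z)-21-phenylhenicos-17-en-2-yne-1,5-diol | OCC#CCC(O)CCCCCCCCCCC/C=C\CCCc1ccccc1
F9 | step 8 | (2Z,17Z)-21-phenylhenicosa-2,17-diene-1,5-diol | OC/C=C\CC(O)CCCCCCCCCCC/C=C\CCCc1ccccc1
F10 | step 8 | 6-[(12Z)-16-phenylhexadec-12-en-1-yl]-5,6-dihydro-2H-pyran-2-one | O=C1C=CCC(CCCCCCCCCCC/C=C\CCCc2ccccc2)O1
F11 | step 8 | 6-[(12Z)-16-phenylhexadec-12-en-1-yl]-5,6-dihydro-2H-pyran-2-ol | OC1C=CCC(CCCCCCCCCCC/C=C\CCCc2ccccc2)O1
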